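**Retrosynthetic overview**
1. Target 25 ⇐ methyl ester 24 ⇐ aldehyde 21 + cinnamylphosphonate 22 (E-selective Horner–Wadsworth–Emmons; the diene is installed last); 21 comes from the terminal alkene of 19.
2. 19 ⇐ 3-methoxy-1,2-dioxolane 16 + ketene silyl acetal 17 (C–C bond formation at a peroxycarbenium ion sets C3).
3. 16 ⇐ tertiary hydroperoxide 13 ⇐ oxetane 12 + H2O2 (invertive opening sets the C5–O–O centre).
4. 12 ⇐ epoxide 5 + 2-methyl-1,3-dithiane 6; 5 ⇐ ketone 4 (asymmetric Corey–Chaykovsky); 4 ⇐ enone 3 (asymmetric conjugate methylation) ⇐ diene 1 + butenone 2 (cross-metathesis).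
5. Ring order: oxirane (step 3), oxetane (step 7), 1,2-dioxolane (step 9); the phenyl ring is bought.

Assumption: in steps 2 and 3 the ligand enantiomer written is taken to give the drawn configuration; if the sense of induction proves opposite, the mirror-image ligand is used.

**Route**

Step 1
Reactants: 1 deca-1,9-diene; 2 but-3-en-2-one
Product: 3 (3E)-dodeca-3,11-dien-2-one
Conditions: 1 (4 equiv), second-generation Grubbs catalyst RuCl2(=CHPh)(PCy3)(H2IMes) (2 mol %), CH2Cl2, 40 °C
Reagents that add atoms: none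
Why: Olefin cross-metathesis of a terminal alkene with the electron-poor enone partner gives the E-enone, and the excess of diene suppresses reaction at both ends.

Step 2
Reactants: 3 (3E)-dodeca-3,11-dien-2-one
Product: 4 (4R)-4-methyldodec-11-en-2-one
Conditions: MeMgBr (1.2 equiv), CuBr·SMe2 (5 mol %), (R)-1-[(S)-2-(diphenylphosphino)ferrocenyl]ethyldicyclohexylphosphine (6 mol %), t-BuOMe, −75 °C; then 1 M HCl
Reagents that add atoms: methylmagnesium bromide C[Mg]Br
Why: Copper-catalysed asymmetric conjugate addition, in which the chiral ferrocenyl diphosphine–copper complex delivers methyl to one face of the enone and so sets the side-chain (R) centre.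

Step 3
Reactants: 4 (4R)-4-methyldodec-11-en-2-one
Product: 5 (2S)-2-methyl-2-[(2R)-2-methyldec-9-en-1-yl]oxirane
Conditions: Me3S(O)I, NaH, THF (ylide preformed); LaLi3[(S)-1,1'-bi-2-naphtholate]3 (5 mol %), (2,4,6-(MeO)3C6H2)3P=O (5 mol %), 5 Å molecular sieves, THF, rt
Reagents that add atoms: trimethylsulfoxonium iodide C[S+](C)(C)=O.[I-]
Why: Catalytic asymmetric Corey–Chaykovsky epoxidation of a methyl ketone, in which the chiral lanthanum–lithium binaphtholate distinguishes methyl from the alkyl chain and sets the quaternary C–O centre (S).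

Step 4
Reactants: 5 (2S)-2-methyl-2-[(2R)-2-methyldec-9-en-1-yl]oxirane; 6 2-methyl-1,3-dithiane
Product: 8 (2S,4R)-2,4-dimethyl-1-(2-methyl-1,3-dithian-2-yl)dodec-11-en-2-ol, via 2-lithio-2-methyl-1,3-dithiane 7 (not isolated)
Conditions: 6, n-BuLi, THF, −20 °C; then 5, −20 °C → rt; H2O
Reagents that add atoms: none
Why: Corey–Seebach acyl-anion opening of the epoxide by SN2 attack at its unsubstituted CH2, which leaves the tertiary carbinol centre untouched.

Step 5
Reactants: 8 (2S,4R)-2,4-dimethyl-1-(2-methyl-1,3-dithian-2-yl)dodec-11-en-2-ol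
Product: 9 (4S,6R)-4-hydroxy-4,6-dimethyltetradec-13-en-2-one
Conditions: MeI, CaCO3, MeCN/H2O (4:1), 45 °C
Reagents that add atoms: water O
Why: S-alkylative dithiane hydrolysis under buffered conditions unmasks the methyl ketone without retro-aldol cleavage or dehydration of the tertiary aldol.

Step 6
Reactants: 9 (4S,6R)-4-hydroxy-4,6-dimethyltetradec-13-en-2-one
Product: 10 (4S,6R)-4,6-dimethyltetradec-13-ene-2,4-diol (both C2 epimers)
Conditions: NaBH4, MeOH, 0 °C
Reagents that add atoms: none
Why: Borohydride reduction of the ketone gives the secondary alcohol unselectively, which is harmless because this carbon is re-oxidised in step 9.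

Step 7
Reactants: 10 (4S,6R)-4,6-dimethyltetradec-13-ene-2,4-diol
Product: 12 (2S)-2,4-dimethyl-2-[(2R)-2-methyldec-9-en-1-yl]oxetane (both C4 epimers), via secondary tosylate 11 (not isolated)
Conditions: n-BuLi (1.0 equiv), THF, −5 °C; TsCl (1.0 equiv); then n-BuLi (1.0 equiv), −5 → 60 °C
Reagents that add atoms: none
Why: One-pot sulfonylation of the less hindered secondary hydroxyl and intramolecular Williamson etherification (4-exo-tet) by the tertiary alkoxide close the oxetane without breaking the C–O bond of the quaternary centre, whose configuration is retained.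

Step 8
Reactants: 12 (2S)-2,4-dimethyl-2-[(2R)-2-methyldec-9-en-1-yl]oxetane
Product: 13 (4R,6R)-4-hydroperoxy-4,6-dimethyltetradec-13-en-2-ol (both C2 epimers)
Conditions: anhydrous H2O2 in Et2O (10 equiv), TMSOTf (0.2 equiv), −78 → 0 °C
Reagents that add atoms: hydrogen peroxide OO
Why: Lewis acid-promoted perhydrolysis of the oxetane occurs at the more substituted carbon by backside attack on the activated tertiary C–O bond, giving the tertiary hydroperoxide with inversion (descriptor S → R) and so setting C5 of the dioxolane.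

Step 9
Reactants: 13 (4R,6R)-4-hydroperoxy-4,6-dimethyltetradec-13-en-2-ol
Product: 15 (5R)-3,5-dimethyl-5-[(2R)-2-methyldec-9-en-1-yl]-1,2-dioxolan-3-ol (both C3 epimers), via hydroperoxy ketone 14 (not isolated)
Conditions: Dess–Martin periodinane (1.2 equiv), CH2Cl2, 0 °C → rt
Reagents that add atoms: none
Why: Dess–Martin oxidation of the secondary alcohol gives a β-hydroperoxy ketone that closes spontaneously (ring–chain tautomerism) to the five-membered peroxyhemiketal, with C5 unaffected.

Step 10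
Reactants: 15 (5R)-3,5-dimethyl-5-[(2R)-2-methyldec-9-en-1-yl]-1,2-dioxolan-3-ol
Product: 16 (5R)-3-methoxy-3,5-dimethyl-5-[(2R)-2-methyldec-9-en-1-yl]-1,2-dioxolane (both C3 epimers)
Conditions: MeOH, pyridinium p-toluenesulfonate (cat.), rt
Reagents that add atoms: methanol CO
Why: Acid-catalysed ketal exchange converts the peroxyhemiketal into the mixed methyl peroxyketal, whose C3 configuration is irrelevant because it is ionised in the next step.

Step 11
Reactants: 16 (5R)-3-methoxy-3,5-dimethyl-5-[(2R)-2-methyldec-9-en-1-yl]-1,2-dioxolane; 17 tert-butyl[(1-methoxyethenyl)oxy]dimethylsilane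
Product: 19 methyl 2-[(3S,5R)-3,5-dimethyl-5-[(2R)-2-methyldec-9-en-1-yl]-1,2-dioxolan-3-yl]acetate, via peroxycarbenium triflate 18 (not isolated)
Conditions: 17 (2 equiv), TMSOTf (0.3 equiv), CH2Cl2, −78 °C; chromatographic removal of the C3 epimer
Reagents that add atoms: none
Why: Mukaiyama-type addition of the ketene silyl acetal to the planar peroxycarbenium ion takes place anti to the larger C5 substituent (the branched chain), giving the (3S) acetate as the expected major isomer in only modest selectivity, so the epimer is separated.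

Step 12
Reactants: 19 methyl 2-[(3S,5R)-3,5-dimethyl-5-[(2R)-2-methyldec-9-en-1-yl]-1,2-dioxolan-3-yl]acetate
Product: 21 methyl 2-[(3S,5R)-3,5-dimethyl-5-[(2R)-2-methyl-9-oxononyl]-1,2-dioxolan-3-yl]acetate, via secondary ozonide 20 (not isolated)
Conditions: O3, CH2Cl2, −78 °C; then PPh3, −78 → 0 °C
Reagents that add atoms: ozone [O-][O+]=O
Why: Ozonolysis with reductive work-up cleaves the only alkene to the aldehyde, while the hindered di-tertiary dialkyl peroxide is inert to ozone and to cold phosphine.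

Step 13
Reactants: 21 methyl 2-[(3S,5R)-3,5-dimethyl-5-[(2R)-2-methyl-9-oxononyl]-1,2-dioxolan-3-yl]acetate; 22 diethyl [(2E)-3-phenylprop-2-en-1-yl]phosphonate
Product: 24 methyl 2-[(3S,5R)-3,5-dimethyl-5-[(2R,9E,11E)-2-methyl-12-phenyldodeca-9,11-dien-1-yl]-1,2-dioxolan-3-yl]acetate, via lithiated phosphonate 23 (not isolated)
Conditions: 22, LiN(SiMe3)2, THF, −78 °C; then 21, −78 → 0 °C
Reagents that add atoms: none
Why: Horner–Wadsworth–Emmons olefination with an allylic phosphonate anion forms the new disubstituted alkene with E geometry and keeps the E styrenyl bond, and the aldehyde reacts far faster than the ester.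

Step 14
Reactants: 24 methyl 2-[(3S,5R)-3,5-dimethyl-5-[(2R,9E,11E)-2-methyl-12-phenyldodeca-9,11-dien-1-yl]-1,2-dioxolan-3-yl]acetate
Product: 25 2-[(3S,5R)-3,5-dimethyl-5-[(2R,9E,11E)-2-methyl-12-phenyldodeca-9,11-dien-1-yl]-1,2-dioxolan-3-yl]acetic acid
Conditions: LiOH·H2O, THF/MeOH/H2O (3:1:1), 0 °C → rt; then 1 M HCl to pH 3
Reagents that add atoms: lithium hydroxide [Li+].[OH-]
Why: Saponification of the methyl ester is safe because both peroxide carbons are quaternary, so no Kornblum–DeLaMare fragmentation is possible and no stereocentre is touched.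

**Compound list**
1 | deca-1,9-diene | C=CCCCCCCC=C | starting material
2 | but-3-en-2-one | CC(=O)C=C | starting material
3 | (3E)-dodeca-3,11-dien-2-one | CC(=O)/C=C/CCCCCCC=C | intermediate
4 | (4R)-4-methyldodec-11-en-2-one | C[C@H](CCCCCCC=C)CC(C)=O | intermediate
5 | (2S)-2-methyl-2-[(2R)-2-methyldec-9-en-1-yl]oxirane | C[C@H](CCCCCCC=C)C[C@@]1(C)CO1 | intermediate
6 | 2-methyl-1,3-dithiane | CC1SCCCS1 | starting material
7 | 2-lithio-2-methyl-1,3-dithiane | [Li]C1(C)SCCCS1 | intermediate (not isolated)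
8 | (2S,4R)-2,4-dimethyl-1-(2-methyl-1,3-dithian-2-yl)dodec-11-en-2-ol | C[C@H](CCCCCCC=C)C[C@@](O)(C)CC1(C)SCCCS1 | intermediate
9 | (4S,6R)-4-hydroxy-4,6-dimethyltetradec-13-en-2-one | C[C@H](CCCCCCC=C)C[C@@](O)(C)CC(C)=O | intermediate
10 | (4S,6R)-4,6-dimethyltetradec-13-ene-2,4-diol, both C2 epimers | C[C@H](CCCCCCC=C)C[C@@](O)(C)CC(C)O | intermediate
11 | (4S,6R)-4-hydroxy-4,6-dimethyltetradec-13-en-2-yl 4-methylbenzenesulfonate, both C2 epimers | C[C@H](CCCCCCC=C)C[C@@](O)(C)CC(C)OS(=O)(=O)c1ccc(C)cc1 | intermediate (not isolated)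
12 | (2S)-2,4-dimethyl-2-[(2R)-2-methyldec-9-en-1-yl]oxetane, both C4 epimers | C[C@H](CCCCCCC=C)C[C@@]1(C)CC(C)O1 | intermediate
13 | (4R,6R)-4-hydroperoxy-4,6-dimethyltetradec-13-en-2-ol, both C2 epimers | C[C@H](CCCCCCC=C)C[C@](OO)(C)CC(C)O | intermediate
14 | (4R,6R)-4-hydroperoxy-4,6-dimethyltetradec-13-en-2-one | C[C@H](CCCCCCC=C)C[C@](OO)(C)CC(C)=O | intermediate (not isolated)
15 | (5R)-3,5-dimethyl-5-[(2R)-2-methyldec-9-en-1-yl]-1,2-dioxolan-3-ol, both C3 epimers | C[C@H](CCCCCCC=C)C[C@]1(C)CC(C)(O)OO1 | intermediate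
16 | (5R)-3-methoxy-3,5-dimethyl-5-[(2R)-2-methyldec-9-en-1-yl]-1,2-dioxolane, both C3 epimers | C[C@H](CCCCCCC=C)C[C@]1(C)CC(C)(OC)OO1 | intermediate
17 | tert-butyl[(1-methoxyethenyl)oxy]dimethylsilane | C=C(OC)O[Si](C)(C)C(C)(C)C | starting material
18 | (5R)-3,5-dimethyl-5-[(2R)-2-methyldec-9-en-1-yl]-1,2-dioxolan-3-ylium trifluoromethanesulfonate | C[C@H](CCCCCCC=C)C[C@]1(C)CC(C)=[O+]O1.[O-]S(=O)(=O)C(F)(F)F | intermediate (not isolated)
19 | methyl 2-[(3S,5R)-3,5-dimethyl-5-[(2R)-2-methyldec-9-en-1-yl]-1,2-dioxolan-3-yl]acetate | C[C@H](CCCCCCC=C)C[C@]1(C)C[C@@](C)(CC(=O)OC)OO1 | intermediate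
20 | methyl 2-[(3S,5R)-3,5-dimethyl-5-[(2R)-2-methyl-8-(1,2,4-trioxolan-3-yl)octyl]-1,2-dioxolan-3-yl]acetate | C[C@H](CCCCCCC1OCOO1)C[C@]2(C)C[C@@](C)(CC(=O)OC)OO2 | intermediate (not isolated)
21 | methyl 2-[(3S,5R)-3,5-dimethyl-5-[(2R)-2-methyl-9-oxononyl]-1,2-dioxolan-3-yl]acetate | C[C@H](CCCCCCC=O)C[C@]1(C)C[C@@](C)(CC(=O)OC)OO1 | intermediate
22 | diethyl [(2E)-3-phenylprop-2-en-1-yl]phosphonate | CCOP(=O)(OCC)C/C=C/c1ccccc1 | starting material
23 | diethyl [(2E)-1-lithio-3-phenylprop-2-en-1-yl]phosphonate | CCOP(=O)(OCC)C([Li])/C=C/c1ccccc1 | intermediate (not isolated)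
24 | methyl 2-[(3S,5R)-3,5-dimethyl-5-[(2R,9E,11E)-2-methyl-12-phenyldodeca-9,11-dien-1-yl]-1,2-dioxolan-3-yl]acetate | C[C@H](CCCCCC/C=C/C=C/c1ccccc1)C[C@]1(C)C[C@@](C)(CC(=O)OC)OO1 | intermediate
25 | 2-[(3S,5R)-3,5-dimethyl-5-[(2R,9E,11E)-2-methyl-12-phenyldodeca-9,11-dien-1-yl]-1,2-dioxolan-3-yl]acetic acid | C[C@H](CCCCCC/C=C/C=C/c1ccccc1)C[C@]1(C)C[C@@](C)(CC(=O)O)OO1 | target

**Totals**
Total step count: 14. Longest linear sequence: 14 steps (1 and 2 to 25); compounds 6, 17 and 22 are bought.

**Three steps most likely to fail, with fallbacks**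

Step 9 (alcohol oxidation beside a free hydroperoxide; the oxidant may attack the OOH group). The fallback sets out from 13 and comes back to the route at 16, bypassing 15. The hydroperoxide is masked first: 2-methoxypropene with catalytic pyridinium p-toluenesulfonate in CH2Cl2 at −20 °C converts the more acidic OOH group of 13 into the peroxyketal (4R,6R)-4-[(2-methoxypropan-2-yl)peroxy]-4,6-dimethyltetradec-13-en-2-ol F1. Dess–Martin periodinane buffered with pyridine then gives the ketone (4R,6R)-4-[(2-methoxypropan-2-yl)peroxy]-4,6-dimethyltetradec-13-en-2-one F2. Pyridinium p-toluenesulfonate in MeOH removes the ketal group, and the liberated hydroperoxy ketone closes and is ketalised in the same flask to 16.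

Step 11 (the facial selectivity at C3 rests on the small size difference between methyl and the branched chain at C5, and may be low). The fallback sets out from 13 and comes back at 19; it forms the ring by O–C3 bond formation instead of C–C bond formation. Compound 13 is taken through F1 to the peroxyketal ketone F2 as described above. Horner–Wadsworth–Emmons reaction of F2 with trimethyl phosphonoacetate (NaH, THF, 0 °C) gives the enoate methyl (5R,7R)-5-[(2-methoxypropan-2-yl)peroxy]-3,5,7-trimethylpentadeca-2,14-dienoate F3 as an E/Z mixture. Pyridinium p-toluenesulfonate in MeOH at 0 °C releases methyl (5R,7R)-5-hydroperoxy-3,5,7-trimethylpentadeca-2,14-dienoate F4. Et2NH in CF3CH2OH then brings about reversible 5-exo oxa-Michael addition of the hydroperoxide to the β-methyl enoate, giving 19 and its C3 epimer under thermodynamic control, which are separated.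

Step 13 (strong base beside a β-peroxy ester, and incomplete E selectivity at the new alkene). The fallback sets out from 19 and comes back at 24, bypassing 20, 21 and 23. Cross-metathesis of 19 with (E)-buta-1,3-dien-1-ylbenzene (3 equiv) and the second-generation Grubbs catalyst RuCl2(=CHPh)(PCy3)(H2IMes) (5 mol %) in CH2Cl2 at 40 °C installs the phenyldiene directly under neutral conditions. It makes no new compound.

**Further compounds**
F1 | step 9 | (4R,6R)-4-[(2-methoxypropan-2-yl)peroxy]-4,6-dimethyltetradec-13-en-2-ol, both C2 epimers | C[C@H](CCCCCCC=C)C[C@](OOC(C)(C)OC)(C)CC(C)O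
F2 | step 9 | (4R,6R)-4-[(2-methoxypropan-2-yl)peroxy]-4,6-dimethyltetradec-13-en-2-one | C[C@H](CCCCCCC=C)C[C@](OOC(C)(C)OC)(C)CC(C)=O
F3 | step 11 | methyl (5R,7R)-5-[(2-methoxypropan-2-yl)peroxy]-3,5,7-trimethylpentadeca-2,14-dienoate, 2E/2Z mixture | C[C@H](CCCCCCC=C)C[C@](OOC(C)(C)OC)(C)CC(C)=CC(=O)OC
F4 | step 11 | methyl (5R,7R)-5-hydroperoxy-3,5,7-trimethylpentadeca-2,14-dienoate, 2E/2Z mixture | C[C@H](CCCCCCC=C)C[C@](OO)(C)CC(C)=CC(=O)OC
F0 | step 13 | none | none
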